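**Plan**

- Retrosynthesis: the C5 ethyl enol ether is the last mask. Ring B is opened at O1–C2 (oxa-Michael addition of O8a to a C4 enone whose carbon chain already sits on C4a). Ring A is cut at C7–C8, C4a–C8a and C6–C7 into a 4,4-dialkyl-3-ethoxycyclobutenone and a siloxyalkyne carrying the hexanoate arm. The cyclobutenone is cut into a dialkylketene (malonate-derived acid) and a 1-ethoxyalkyne that bears the future C4–C3–C2 unit.
- Enabling feature: ring A is a cyclohexa-2,4-dienone oxygenated at C5, C7 and C8a whose C6 is quaternary, so a vinylketene–ynol ether annulation builds it and cannot run on to a phenol.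
- Forward order: cyclobutane arm (steps 1–6), malonate chain and cyclobutenone (7–11), siloxyalkyne (12–15), ring A (16), ring B (17–18), release of O5 (19).
- Stereochemistry: cyclobutane C2 comes from a ligand-controlled Rh-catalysed alkenyl addition and C1 from equilibration to trans. The hexanoate C3 comes from a ligand-controlled Rh-catalysed conjugate alkynylation. C6 arises without control in the key step and the epimers are separated after ring B closure. The carbinol centre is transient.
- Atom labels O1, C2–C4, C4a, C5–C8, C8a are those of the final chromane-4,7-dione and are used for ring A from step 16 on.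

Key step: step 16

Remark: the ligand antipodes named in steps 3 and 12 are assigned by analogy with related Rh-catalysed additions; if a test reaction shows the opposite sense, the antipodal ligand is used with no other change.

Remark: the cyclobutane keeps the trans geometry fixed in steps 3–4 throughout; only the CIP letter at its C1 alternates with the priority of the attached CH2 group.

**Route**

Step 1
Reactants: 1 3,3-dimethylcyclobutane-1-carboxylic acid
Product: 2 ethyl 3,3-dimethylcyclobutane-1-carboxylate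
Conditions: EtOH, H2SO4 (cat.), reflux
Reagents that add atoms: ethanol, CCO
Why: Fischer esterification gives the enolisable ester needed for step 2; no stereocentre is involved.

Step 2
Reactants: 2 ethyl 3,3-dimethylcyclobutane-1-carboxylate
Product: 4 ethyl 3,3-dimethylcyclobut-1-ene-1-carboxylate, via selenide 3 (not isolated)
Conditions: LiN(iPr)2, THF, −78 °C; PhSeBr, −78 °C; then 30% H2O2, pyridine, CH2Cl2, 0 °C to rt
Reagents that add atoms: none
Why: α-Selenenylation of the lithium ester enolate and oxidation trigger a selenoxide syn-elimination, which can only place the double bond toward the equivalent C2/C4 positions and so should give the strained conjugated cyclobutene ester.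

Step 3
Reactants: 4 ethyl 3,3-dimethylcyclobut-1-ene-1-carboxylate; 5 potassium trifluoro(prop-1-en-2-yl)borate (2 equiv)
Product: 6 ethyl (2R)-3,3-dimethyl-2-(prop-1-en-2-yl)cyclobutane-1-carboxylate (C1 epimer mixture)
Conditions: [Rh(cod)2]BF4 (3 mol %), (S)-BINAP (3.3 mol %), toluene/H2O (10:1), 100 °C
Reagents that add atoms: none
Why: Hayashi–Miyaura-type Rh-catalysed asymmetric 1,4-addition; the isopropenyl–rhodium/BINAP species carbometalates the strain-activated enoate on the ligand-selected face, which sets C2 as R, and protonation of the rhodium enolate leaves C1 as a mixture that step 4 corrects.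

Step 4
Reactants: 6 ethyl (2R)-3,3-dimethyl-2-(prop-1-en-2-yl)cyclobutane-1-carboxylate
Product: 7 ethyl (1R,2R)-3,3-dimethyl-2-(prop-1-en-2-yl)cyclobutane-1-carboxylate
Conditions: NaOEt (0.2 equiv), EtOH, 50 °C
Reagents that add atoms: none
Why: Reversible deprotonation α to the ester equilibrates C1 to the thermodynamically preferred trans arrangement of CO2Et and isopropenyl, while the non-acidic C2 keeps its configuration.

Step 5
Reactants: 7 ethyl (1R,2R)-3,3-dimethyl-2-(prop-1-en-2-yl)cyclobutane-1-carboxylate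
Product: 8 [(1R,2R)-3,3-dimethyl-2-(prop-1-en-2-yl)cyclobutyl]methanol
Conditions: LiAlH4, Et2O, 0 °C
Reagents that add atoms: none
Why: Hydride reduction of the ester to the primary alcohol leaves the unactivated alkene and both stereocentres untouched.

Step 6
Reactants: 8 [(1R,2R)-3,3-dimethyl-2-(prop-1-en-2-yl)cyclobutyl]methanol
Product: 9 (1R,2R)-1-(iodomethyl)-3,3-dimethyl-2-(prop-1-en-2-yl)cyclobutane
Conditions: PPh3, I2, imidazole, CH2Cl2, 0 °C to rt
Reagents that add atoms: iodine, II
Why: Appel-type iodination proceeds by SN2 displacement of the oxyphosphonium at the primary carbon, so no cyclobutylcarbinyl cation and hence no ring expansion should arise.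

Step 7
Reactants: 9 (1R,2R)-1-(iodomethyl)-3,3-dimethyl-2-(prop-1-en-2-yl)cyclobutane; 10 diethyl malonate (3 equiv)
Product: 11 diethyl 2-{[(1R,2R)-3,3-dimethyl-2-(prop-1-en-2-yl)cyclobutyl]methyl}propanedioate
Conditions: NaH, 10, DMF, 0 °C; then 9, 70 °C
Reagents that add atoms: none
Why: Malonic ester alkylation (SN2) of the soft sodium malonate on the β-branched primary iodide; excess malonate suppresses dialkylation and the weakly basic nucleophile limits E2.

Step 8
Reactants: 11 diethyl 2-{[(1R,2R)-3,3-dimethyl-2-(prop-1-en-2-yl)cyclobutyl]methyl}propanedioate; 12 1-bromo-3-methylbut-2-ene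
Product: 13 diethyl 2-{[(1S,2R)-3,3-dimethyl-2-(prop-1-en-2-yl)cyclobutyl]methyl}-2-(3-methylbut-2-en-1-yl)propanedioate
Conditions: NaH, THF, 0 °C; then 12, rt
Reagents that add atoms: none
Why: The second malonate alkylation uses the reactive allylic bromide, so the quaternary carbon (the future C6) should form readily by SN2.

Step 9
Reactants: 13 diethyl 2-{[(1S,2R)-3,3-dimethyl-2-(prop-1-en-2-yl)cyclobutyl]methyl}-2-(3-methylbut-2-en-1-yl)propanedioate
Product: 15 2-{[(1R,2R)-3,3-dimethyl-2-(prop-1-en-2-yl)cyclobutyl]methyl}-5-methylhex-4-enoic acid (both C2 epimers), via diacid 14 (not isolated)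
Conditions: KOH, EtOH/H2O, 80 °C; aq KHSO4, 0 °C; then pyridine, 115 °C
Reagents that add atoms: potassium hydroxide, [K+].[OH-]
Why: Saponification and thermal decarboxylation of the dialkylmalonic acid through its cyclic transition state give the α,α-dialkylacetic acid; the new α-centre is unselective and irrelevant because it becomes the sp2 ketene carbon in step 11.

Step 10
Reactants: 16 ethoxyethyne; 17 3-methylbut-2-enal
Product: 19 triethyl[(1-ethoxy-5-methylhex-4-en-1-yn-3-yl)oxy]silane (racemic), via lithium alkoxide 18 (not isolated)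
Conditions: n-BuLi, THF, −78 °C; 17, −78 °C; then Et3SiCl, −78 to 0 °C
Reagents that add atoms: chlorotriethylsilane, CC[Si](Cl)(CC)CC
Why: 1,2-Addition of lithiated ethoxyethyne to the enal carbonyl and in-flask O-silylation avoid isolating the Meyer–Schuster-prone ethoxyalkynyl carbinol; the racemic carbinol centre is oxidised away in step 18.

Step 11
Reactants: 15 2-{[(1R,2R)-3,3-dimethyl-2-(prop-1-en-2-yl)cyclobutyl]methyl}-5-methylhex-4-enoic acid; 19 triethyl[(1-ethoxy-5-methylhex-4-en-1-yn-3-yl)oxy]silane (1.5 equiv)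
Product: 22 4-{[(1S,2R)-3,3-dimethyl-2-(prop-1-en-2-yl)cyclobutyl]methyl}-3-ethoxy-4-(3-methylbut-2-en-1-yl)-2-{3-methyl-1-[(triethylsilyl)oxy]but-2-en-1-yl}cyclobut-2-en-1-one (epimers at ring C4 and at the silyloxy carbon), via acid chloride 20 (not isolated), via ketene 21 (not isolated)
Conditions: 1-chloro-N,N,2-trimethylprop-1-en-1-amine, CH2Cl2, 0 °C to rt; then 19, Et3N, CH2Cl2, 40 °C
Reagents that add atoms: none
Why: The neutral chloroenamine gives the acid chloride without HCl, Et3N dehydrochlorination generates the dialkylketene, and its [2+2] cycloaddition with the ynol ether is regioselective because the ketene carbonyl carbon bonds to the nucleophilic β-carbon of the alkoxyalkyne, giving the 3-ethoxycyclobutenone; both uncontrolled centres are destroyed later.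

Step 12
Reactants: 23 (E)-hex-2-enal; 24 ethynyltri(propan-2-yl)silane
Product: 25 (3R)-3-{[tri(propan-2-yl)silyl]ethynyl}hexanal
Conditions: [Rh(OAc)(C2H4)2]2 (2.5 mol %), (S)-DTBM-SEGPHOS (5.5 mol %), MeOH, 40 °C
Reagents that add atoms: none
Why: Rh-catalysed asymmetric conjugate alkynylation; the silylalkynyl–rhodium/bisphosphine species adds to the enal β-carbon on the ligand-selected face and sets the side-chain stereocentre as R, while the bulky silyl group suppresses alkyne dimerisation.

Step 13
Reactants: 25 (3R)-3-{[tri(propan-2-yl)silyl]ethynyl}hexanal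
Product: 26 (3R)-3-{[tri(propan-2-yl)silyl]ethynyl}hexanoic acid
Conditions: NaClO2, NaH2PO4, 2-methylbut-2-ene, t-BuOH/H2O, rt
Reagents that add atoms: sodium chlorite, [Na+].[O-]Cl=O
Why: Pinnick oxidation converts the aldehyde into the acid under buffered conditions that leave the silylalkyne and the β-stereocentre untouched.

Step 14
Reactants: 26 (3R)-3-{[tri(propan-2-yl)silyl]ethynyl}hexanoic acid
Product: 27 (3R)-3-ethynylhexanoic acid
Conditions: Bu4NF (2.5 equiv), THF, rt
Reagents that add atoms: none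
Why: Fluoride cleaves the C(sp)–Si bond to free the terminal alkyne; the propargylic stereocentre carries no hydrogen acidic enough to be touched.

Step 15
Reactants: 27 (3R)-3-ethynylhexanoic acid
Product: 29 tri(propan-2-yl)silyl (3R)-3-({[tri(propan-2-yl)silyl]oxy}ethynyl)hexanoate, via dilithium ynolate 28 (not isolated)
Conditions: LiN(SiMe3)2 (3.2 equiv), THF, −78 °C; t-BuOOH (1.05 equiv), −78 to 0 °C; then iPr3SiOTf (2.3 equiv), −78 to 0 °C
Reagents that add atoms: tert-butyl hydroperoxide, CC(C)(C)OO; tri(propan-2-yl)silyl trifluoromethanesulfonate, CC(C)[Si](OS(=O)(=O)C(F)(F)F)(C(C)C)C(C)C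
Why: With the carboxyl shielded as its lithium salt, the lithium acetylide is oxidised by lithium tert-butyl peroxide to the lithium ynolate (the known acetylide-to-ynolate oxidation), and the bulky silyl triflate silylates the ynolate on oxygen and the carboxylate, giving the siloxyalkyne as its silyl ester.

Step 16
Reactants: 22 the 3-ethoxycyclobutenone of step 11; 29 tri(propan-2-yl)silyl (3R)-3-({[tri(propan-2-yl)silyl]oxy}ethynyl)hexanoate (1.5 equiv)
Product: 33 ring A cyclohexa-2,4-dienone with C7 ketone/C8 hexanoate arm/C8a OSi(iPr)3/C4a CH(OSiEt3)CH=CMe2/C5 OEt/C6 quaternary (both C6 epimers), via vinylketene 30 (not isolated), via alkenylcyclobutenone 31 (not isolated), via dienylketene 32 (not isolated)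
Conditions: toluene (1 M), 110 °C, sealed tube; chromatography on Et3N-deactivated silica
Reagents that add atoms: none
Why: Heating opens cyclobutenone 22 by 4π-electrocyclic ring opening to vinylketene 30, whose ketene carbon (C7) is attacked by the oxygen-remote, nucleophilic carbon of siloxyalkyne 29 in a regioselective [2+2] cycloaddition that forms C7–C8 and C4a–C8a and gives the 4-alkenylcyclobutenone 31. A second 4π opening gives dienylketene 32, and thermally allowed disrotatory 6π-electrocyclisation forms C6–C7 and so closes ring A as a six-membered carbocycle. The closest known reaction is the Danheiser benzannulation of cyclobutenones with siloxyalkynes; here the cascade halts at the cyclohexa-2,4-dienone because C6 carries two carbon substituents and no hydrogen to tautomerise. The new stereocentre C6 has no controlling element, since the two helical senses of the closure differ only through the remote cyclobutane and side-chain centres, so both C6 epimers are expected and are carried on for separation in step 18. The step needs the ketene–ynol ether regiochemistry, which the polarity of the partners (electrophilic ketene carbon, nucleophilic β-carbon of the ynol ether) secures, and it needs bimolecular capture of 30 to outrun its 1,5-hydrogen shift and its intramolecular [2+2] with the prenyl alkene, which the reversible ring opening, the high concentration and the excess of the electron-rich alkyne should secure.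

Step 17
Reactants: 33 ring A dienone of step 16
Product: 34 desilylated ring A dienone with free O8a enol/free C4 carbinol/free carboxylic acid/C5 OEt (both C6 epimers)
Conditions: Bu4NF (3.5 equiv), THF, 0 °C; pH 7 phosphate buffer
Reagents that add atoms: none
Why: Fluoride removes the two triisopropylsilyl groups (vinylogous silyl ester and silyl ester) and the triethylsilyl ether while the ethyl enol ether stays, so O8a is the only free ring oxygen; the neutral work-up avoids acid-promoted ionisation of the allylic carbinol.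

Step 18
Reactants: 34 desilylated ring A dienone of step 17
Product: 36 (3R)-3-[(6R)-6-{[(1S,2R)-3,3-dimethyl-2-(prop-1-en-2-yl)cyclobutyl]methyl}-5-ethoxy-2,2-dimethyl-6-(3-methylbut-2-en-1-yl)-4,7-dioxo-3,4,6,7-tetrahydro-2H-chromen-8-yl]hexanoic acid, via enone 35 (not isolated)
Conditions: MnO2, CH2Cl2, rt; filter; then DBU, CH2Cl2, rt; preparative HPLC
Reagents that add atoms: none
Why: MnO2 oxidises the doubly allylic carbinol to the enone without touching the other alkenes, and base-mediated 6-endo-trig oxa-Michael addition of the O8a enol to the β,β-dimethyl enone closes ring B; because O5 is ethylated only O8a can cyclise, the carbinol epimers converge, and the C6 epimers are separated here.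

Step 19
Reactants: 36 the C5 ethyl ether of the target
Product: 37 (3R)-3-[(6R)-6-{[(1S,2R)-3,3-dimethyl-2-(prop-1-en-2-yl)cyclobutyl]methyl}-5-hydroxy-2,2-dimethyl-6-(3-methylbut-2-en-1-yl)-4,7-dioxo-3,4,6,7-tetrahydro-2H-chromen-8-yl]hexanoic acid (CNP0358381.1)
Conditions: LiOH, THF/H2O (3:1), 0 °C to rt; then 0.5 M HCl to pH 3, 0 °C
Reagents that add atoms: lithium hydroxide, [Li+].[OH-]
Why: Hydroxide adds to C5 of the vinylogous ester activated by the C4 ketone and expels ethoxide (addition–elimination), giving the enolised trione as its anion, which should resist retro-oxa-Michael opening; no stereocentre carries an acidic hydrogen and the cold, brief acidification spares the prenyl and isopropenyl groups.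

**Compound list**

1 | 3,3-dimethylcyclobutane-1-carboxylic acid | CC1(C)CC(C(=O)O)C1 | starting material
2 | ethyl 3,3-dimethylcyclobutane-1-carboxylate | CCOC(=O)C1CC(C)(C)C1 | intermediate
3 | ethyl 3,3-dimethyl-1-(phenylselanyl)cyclobutane-1-carboxylate | CCOC(=O)C1([Se]c2ccccc2)CC(C)(C)C1 | intermediate
4 | ethyl 3,3-dimethylcyclobut-1-ene-1-carboxylate | CCOC(=O)C1=CC(C)(C)C1 | intermediate
5 | potassium trifluoro(prop-1-en-2-yl)borate | C=C(C)[B-](F)(F)F.[K+] | starting material
6 | ethyl (2R)-3,3-dimethyl-2-(prop-1-en-2-yl)cyclobutane-1-carboxylate, C1 epimer mixture | C=C(C)[C@H]1C(C(=O)OCC)CC1(C)C | intermediate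
7 | ethyl (1R,2R)-3,3-dimethyl-2-(prop-1-en-2-yl)cyclobutane-1-carboxylate (trans) | C=C(C)[C@H]1[C@H](C(=O)OCC)CC1(C)C | intermediate
8 | [(1R,2R)-3,3-dimethyl-2-(prop-1-en-2-yl)cyclobutyl]methanol | C=C(C)[C@H]1[C@H](CO)CC1(C)C | intermediate
9 | (1R,2R)-1-(iodomethyl)-3,3-dimethyl-2-(prop-1-en-2-yl)cyclobutane | C=C(C)[C@H]1[C@H](CI)CC1(C)C | intermediate
10 | diethyl malonate | CCOC(=O)CC(=O)OCC | starting material
11 | diethyl 2-{[(1R,2R)-3,3-dimethyl-2-(prop-1-en-2-yl)cyclobutyl]methyl}propanedioate | C=C(C)[C@H]1[C@H](CC(C(=O)OCC)C(=O)OCC)CC1(C)C | intermediate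
12 | 1-bromo-3-methylbut-2-ene | CC(C)=CCBr | starting material
13 | diethyl 2-{[(1S,2R)-3,3-dimethyl-2-(prop-1-en-2-yl)cyclobutyl]methyl}-2-(3-methylbut-2-en-1-yl)propanedioate | C=C(C)[C@H]1[C@H](CC(CC=C(C)C)(C(=O)OCC)C(=O)OCC)CC1(C)C | intermediate
14 | 2-{[(1S,2R)-3,3-dimethyl-2-(prop-1-en-2-yl)cyclobutyl]methyl}-2-(3-methylbut-2-en-1-yl)propanedioic acid | C=C(C)[C@H]1[C@H](CC(CC=C(C)C)(C(=O)O)C(=O)O)CC1(C)C | intermediate
15 | 2-{[(1R,2R)-3,3-dimethyl-2-(prop-1-en-2-yl)cyclobutyl]methyl}-5-methylhex-4-enoic acid, both C2 epimers | C=C(C)[C@H]1[C@H](CC(CC=C(C)C)C(=O)O)CC1(C)C | intermediate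
16 | ethoxyethyne | CCOC#C | starting material
17 | 3-methylbut-2-enal | CC(C)=CC=O | starting material
18 | lithium 1-ethoxy-5-methylhex-4-en-1-yn-3-olate (racemic) | CCOC#CC([O-])C=C(C)C.[Li+] | intermediate
19 | triethyl[(1-ethoxy-5-methylhex-4-en-1-yn-3-yl)oxy]silane (racemic) | CCOC#CC(O[Si](CC)(CC)CC)C=C(C)C | intermediate
20 | 2-{[(1R,2R)-3,3-dimethyl-2-(prop-1-en-2-yl)cyclobutyl]methyl}-5-methylhex-4-enoyl chloride, both C2 epimers | C=C(C)[C@H]1[C@H](CC(CC=C(C)C)C(=O)Cl)CC1(C)C | intermediate
21 | 2-{[(1S,2R)-3,3-dimethyl-2-(prop-1-en-2-yl)cyclobutyl]methyl}-5-methylhexa-1,4-dien-1-one (ketene) | C=C(C)[C@H]1[C@H](CC(CC=C(C)C)=C=O)CC1(C)C | intermediate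
22 | 4-{[(1S,2R)-3,3-dimethyl-2-(prop-1-en-2-yl)cyclobutyl]methyl}-3-ethoxy-4-(3-methylbut-2-en-1-yl)-2-{3-methyl-1-[(triethylsilyl)oxy]but-2-en-1-yl}cyclobut-2-en-1-one, epimers at ring C4 and at the silyloxy carbon | C=C(C)[C@H]1[C@H](CC2(CC=C(C)C)C(=O)C(C(O[Si](CC)(CC)CC)C=C(C)C)=C2OCC)CC1(C)C | intermediate
23 | (E)-hex-2-enal | CCC/C=C/C=O | starting material
24 | ethynyltri(propan-2-yl)silane | C#C[Si](C(C)C)(C(C)C)C(C)C | starting material
25 | (3R)-3-{[tri(propan-2-yl)silyl]ethynyl}hexanal | CCC[C@@H](C#C[Si](C(C)C)(C(C)C)C(C)C)CC=O | intermediate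
26 | (3R)-3-{[tri(propan-2-yl)silyl]ethynyl}hexanoic acid | CCC[C@@H](C#C[Si](C(C)C)(C(C)C)C(C)C)CC(=O)O | intermediate
27 | (3R)-3-ethynylhexanoic acid | CCC[C@@H](C#C)CC(=O)O | intermediate
28 | dilithium (3R)-3-(oxidoethynyl)hexanoate (ynolate carboxylate) | CCC[C@@H](C#C[O-])CC(=O)[O-].[Li+].[Li+] | intermediate
29 | tri(propan-2-yl)silyl (3R)-3-({[tri(propan-2-yl)silyl]oxy}ethynyl)hexanoate | CCC[C@@H](C#CO[Si](C(C)C)(C(C)C)C(C)C)CC(=O)O[Si](C(C)C)(C(C)C)C(C)C | intermediate
30 | vinylketene from ring opening of 22: O=C=C[CH(OSiEt3)CH=CMe2]–C(OEt)=C(prenyl)(CH2-cyclobutyl), alkene geometry and carbinol centre undefined | C=C(C)[C@H]1[C@H](CC(CC=C(C)C)=C(OCC)C(=C=O)C(O[Si](CC)(CC)CC)C=C(C)C)CC1(C)C | intermediate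
31 | 4-alkenylcyclobut-2-en-1-one from [2+2] of 30 with 29: C2 hexanoate arm, C3 OSi(iPr)3, C4 bearing CH(OSiEt3)CH=CMe2 and the ethoxy-dialkylvinyl group; stereo at C4, the alkene and the carbinol undefined | C=C(C)[C@H]1[C@H](CC(CC=C(C)C)=C(OCC)C2(C(O[Si](CC)(CC)CC)C=C(C)C)C(=O)C([C@H](CCC)CC(=O)O[Si](C(C)C)(C(C)C)C(C)C)=C2O[Si](C(C)C)(C(C)C)C(C)C)CC1(C)C | intermediate
32 | dienylketene from ring opening of 31: O=C=C(hexanoate arm)–C(OSi(iPr)3)=C[CH(OSiEt3)CH=CMe2]–C(OEt)=C(prenyl)(CH2-cyclobutyl), alkene geometries undefined | C=C(C)[C@H]1[C@H](CC(CC=C(C)C)=C(OCC)C(C(O[Si](CC)(CC)CC)C=C(C)C)=C(O[Si](C(C)C)(C(C)C)C(C)C)C(=C=O)[C@H](CCC)CC(=O)O[Si](C(C)C)(C(C)C)C(C)C)CC1(C)C | intermediate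
33 | ring A cyclohexa-2,4-dienone: C7 ketone, C8 (R)-CH(nPr)CH2CO2Si(iPr)3, C8a OSi(iPr)3, C4a CH(OSiEt3)CH=CMe2, C5 OEt, C6 prenyl and [(1S,2R)-3,3-dimethyl-2-(prop-1-en-2-yl)cyclobutyl]methyl; both C6 epimers, both carbinol epimers | C=C(C)[C@H]1[C@H](CC2(CC=C(C)C)C(=O)C([C@H](CCC)CC(=O)O[Si](C(C)C)(C(C)C)C(C)C)=C(O[Si](C(C)C)(C(C)C)C(C)C)C(C(O[Si](CC)(CC)CC)C=C(C)C)=C2OCC)CC1(C)C | intermediate
34 | ring A dienone with free O8a enol, C4a CH(OH)CH=CMe2, C5 OEt and free (3R)-hexanoic acid arm; both C6 epimers, both carbinol epimers | C=C(C)[C@H]1[C@H](CC2(CC=C(C)C)C(=O)C([C@H](CCC)CC(=O)O)=C(O)C(C(O)C=C(C)C)=C2OCC)CC1(C)C | intermediate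
35 | ring A dienone with free O8a enol, C4a C(=O)CH=CMe2, C5 OEt and free (3R)-hexanoic acid arm; both C6 epimers | C=C(C)[C@H]1[C@H](CC2(CC=C(C)C)C(=O)C([C@H](CCC)CC(=O)O)=C(O)C(C(=O)C=C(C)C)=C2OCC)CC1(C)C | intermediate
36 | (3R)-3-[(6R)-6-{[(1S,2R)-3,3-dimethyl-2-(prop-1-en-2-yl)cyclobutyl]methyl}-5-ethoxy-2,2-dimethyl-6-(3-methylbut-2-en-1-yl)-4,7-dioxo-3,4,6,7-tetrahydro-2H-chromen-8-yl]hexanoic acid | C=C(C)[C@H]1[C@H](C[C@]2(CC=C(C)C)C(=O)C([C@H](CCC)CC(=O)O)=C3OC(C)(C)CC(=O)C3=C2OCC)CC1(C)C | intermediate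
37 | (3R)-3-[(6R)-6-{[(1S,2R)-3,3-dimethyl-2-(prop-1-en-2-yl)cyclobutyl]methyl}-5-hydroxy-2,2-dimethyl-6-(3-methylbut-2-en-1-yl)-4,7-dioxo-3,4,6,7-tetrahydro-2H-chromen-8-yl]hexanoic acid (CNP0358381.1) | C=C(C)[C@H]1[C@H](C[C@]2(CC=C(C)C)C(=O)C([C@H](CCC)CC(=O)O)=C3OC(C)(C)CC(=O)C3=C2O)CC1(C)C | target

**Totals**

Total step count: 19.
Longest linear sequence: 14 steps (1–9, 11, 16–19).

**Steps most likely to fail, with fallbacks**

Step 16. Steric congestion around the fully substituted vinylketene may slow the bimolecular cycloaddition with the siloxyalkyne, so that unimolecular decay of the vinylketene (1,5-hydrogen shift, intramolecular cycloaddition onto the prenyl alkene) takes over, or the cascade may stall before the 6π closure. The fallback keeps the annulation but moves the C4 carbon to a later stage. It sets out from 15: ketene 21, generated as in step 11, is trapped with the terminal ynol ether 16 to give the 2-unsubstituted cyclobutenone F1. Heating F1 with 29 in toluene runs the same cascade and gives the C4a–H ring A dienone F2, whose C6 epimers can be separated at once. N-Iodosuccinimide in dry MeCN at low temperature iodinates the only free ring position and gives the C4a iodide F3. Carbonylative Stille coupling with tributyl(2-methylprop-1-en-1-yl)stannane under CO (Pd(PPh3)4, LiCl, THF, 60 °C) gives the C4a senecioyl dienone F4. Bu4NF then removes both silyl groups and the freed O8a closes ring B, which returns to 36.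

Step 11. Dehydrochlorination of the α,α-dialkyl acid chloride may be slow and the hindered ketene may add sluggishly to an internal ynol ether, so that ketene dimerisation and acylation side paths compete. The fallback replaces the ketene by a far more electrophilic keteniminium ion. It sets out from 15 by way of 20: dimethylamine converts 20 into the N,N-dimethylamide F5. Tf2O with 2,6-di-tert-butyl-4-methylpyridine in CH2Cl2 (−78 °C to rt) gives the keteniminium triflate F6. Its [2+2] cycloaddition with 19, of the same regiochemistry, gives the cyclobuteniminium triflate F7, and aqueous NaHCO3 hydrolysis returns to 22.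

Step 3. Carbometalation next to the quaternary C3 may be slow, with protodeboronation of the alkenylboron reagent and eroded enantioselectivity. The fallback takes the stereochemistry from a separation instead of a catalyst. It sets out from 4: CuBr·SMe2-catalysed conjugate addition of isopropenylmagnesium bromide (Me3SiCl, THF, −40 °C), followed by NaOEt/EtOH equilibration, gives the racemic trans ester F8. LiAlH4 reduction gives the racemic trans alcohol F9, and preparative chiral SFC delivers the (1R,2R)-enantiomer, which returns to 8.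

Further compounds
F1 | step 16 | 4-{[(1S,2R)-3,3-dimethyl-2-(prop-1-en-2-yl)cyclobutyl]methyl}-3-ethoxy-4-(3-methylbut-2-en-1-yl)cyclobut-2-en-1-one, both C4 epimers | C=C(C)[C@H]1[C@H](CC2(CC=C(C)C)C(=O)C=C2OCC)CC1(C)C
F2 | step 16 | (6R) ring A dienone with C4a–H: C7 ketone, C8 (R)-CH(nPr)CH2CO2Si(iPr)3, C8a OSi(iPr)3, C5 OEt, C6 prenyl and cyclobutylmethyl | C=C(C)[C@H]1[C@H](C[C@]2(CC=C(C)C)C(=O)C([C@H](CCC)CC(=O)O[Si](C(C)C)(C(C)C)C(C)C)=C(O[Si](C(C)C)(C(C)C)C(C)C)C=C2OCC)CC1(C)C
F3 | step 16 | C4a-iodo derivative of F2 | C=C(C)[C@H]1[C@H](C[C@]2(CC=C(C)C)C(=O)C([C@H](CCC)CC(=O)O[Si](C(C)C)(C(C)C)C(C)C)=C(O[Si](C(C)C)(C(C)C)C(C)C)C(I)=C2OCC)CC1(C)C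
F4 | step 16 | C4a-(3-methylbut-2-enoyl) derivative of F2 | C=C(C)[C@H]1[C@H](C[C@]2(CC=C(C)C)C(=O)C([C@H](CCC)CC(=O)O[Si](C(C)C)(C(C)C)C(C)C)=C(O[Si](C(C)C)(C(C)C)C(C)C)C(C(=O)C=C(C)C)=C2OCC)CC1(C)C
F5 | step 11 | 2-{[(1R,2R)-3,3-dimethyl-2-(prop-1-en-2-yl)cyclobutyl]methyl}-N,N,5-trimethylhex-4-enamide, both C2 epimers | C=C(C)[C@H]1[C@H](CC(CC=C(C)C)C(=O)N(C)C)CC1(C)C
F6 | step 11 | keteniminium triflate derived from F5 | C=C(C)[C@H]1[C@H](CC(CC=C(C)C)=C=[N+](C)C)CC1(C)C.[O-]S(=O)(=O)C(F)(F)F
F7 | step 11 | N,N-dimethylcyclobut-2-en-1-iminium triflate corresponding to 22 | C=C(C)[C@H]1[C@H](CC2(CC=C(C)C)C(=[N+](C)C)C(C(O[Si](CC)(CC)CC)C=C(C)C)=C2OCC)CC1(C)C.[O-]S(=O)(=O)C(F)(F)F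
F8 | step 3 | racemic ethyl trans-3,3-dimethyl-2-(prop-1-en-2-yl)cyclobutane-1-carboxylate | C=C(C)[C@H]1[C@H](C(=O)OCC)CC1(C)C.C=C(C)[C@@H]1[C@@H](C(=O)OCC)CC1(C)C
F9 | step 3 | racemic [trans-3,3-dimethyl-2-(prop-1-en-2-yl)cyclobutyl]methanol | C=C(C)[C@H]1[C@H](CO)CC1(C)C.C=C(C)[C@@H]1[C@@H](CO)CC1(C)C
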